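## Retrosynthetic overview

1. Target ⇐ C4 alcohol (acetylation) ⇐ racemic alcohol, resolved as diastereomeric camphanate esters ⇐ bicyclic enedione (1,2-reduction of the C4 carbonyl).
2. Key disconnection: the C1–C7 and C5–C6 bonds are cut together (retro cationic [5+2] cycloaddition), giving two fragments of comparable size: a 2-allyl-tetramethoxy para-quinone monoketal (fragment A) and (E)-1-(3,4,5-trimethoxyphenyl)propene (fragment B).
3. Fragment A ⇐ 6-allyl-2,3,4-trimethoxyphenol (oxidative ketalisation) ⇐ 4-dienyl-4-methoxycyclobutenone (Moore ring expansion) ⇐ dimethyl squarate + (E)-1-iodopenta-1,4-diene.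
4. Fragment B ⇐ 5-bromo-1,2,3-trimethoxybenzene + (E)-propenylboronic acid (Suzuki coupling); the bromide ⇐ resorcinol by methylation, ortho-lithiation/oxidation, para-bromination and methylation.
5. Ring order: the benzene ring of fragment A is made from the four-membered ring and then dearomatised; the five- and seven-membered rings of the bicyclo[3.2.1]octane are closed together in the [5+2] step; the aryl ring of fragment B comes from resorcinol.

Assumption: all bicyclic compounds are numbered as the target is (C1 allyl bridgehead, C2=C3, C4 oxygenated carbon, C5 methoxy bridgehead, C6 aryl, C7 methyl, C8 bridging carbonyl); read this way the target is (1S,4R,5S,6R,7S), with aryl endo (anti to C8), methyl exo and the acetoxy group on the C4 face turned towards the C6–C7 bridge (in the 4-oxo precursor the same C5 geometry is labelled R because the CIP priorities change).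

## Route

Step 1
Reactants: 1 squaric acid (3,4-dihydroxycyclobut-3-ene-1,2-dione)
Product: 2 dimethyl squarate (3,4-dimethoxycyclobut-3-ene-1,2-dione)
Conditions: HC(OMe)3 (2.2 equiv), MeOH, reflux
Reagents that add atoms: methanol, CO; trimethyl orthoformate, COC(OC)OC
Why: Orthoester-driven esterification of the vinylogous diacid, pushed to completion because the orthoformate consumes the water released; no stereocentre is formed.

Step 2
Reactants: 3 pent-1-en-4-yne
Product: 5 (1E)-1-iodopenta-1,4-diene, via Cp2Zr(Cl)-alkenyl complex 4 (not isolated)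
Conditions: Cp2Zr(H)Cl (1.0 equiv), CH2Cl2, 0 °C → rt; then I2, 0 °C
Reagents that add atoms: iodine, [I][I]
Why: Hydrozirconation–iodination: Zr–H adds syn across the terminal alkyne faster than across the monosubstituted alkene with zirconium on the terminal carbon, and iodinolysis of the C–Zr bond occurs with retention, so only the E-alkenyl iodide forms.

Step 3
Reactants: 5 (1E)-1-iodopenta-1,4-diene; 2 dimethyl squarate
Product: 8 2,3,4-trimethoxy-4-[(1E)-penta-1,4-dien-1-yl]cyclobut-2-en-1-one (racemic), via dienyllithium 6 (not isolated), via lithium alkoxide 7 (not isolated)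
Conditions: 5, t-BuLi (2 equiv), Et2O, −78 °C; then 2, THF, −78 °C; then methyl triflate (MeOTf), −78 → 0 °C
Reagents that add atoms: methyl triflate, COS(=O)(=O)C(F)(F)F
Why: Lithium–iodine exchange with retention of alkene geometry, 1,2-addition of the alkenyllithium to one of the two equivalent squarate carbonyls and O-methylation of the tertiary alkoxide give the 4-alkenyl-4-methoxycyclobutenone; the new carbinol centre is racemic and is destroyed in the next step.

Step 4
Reactants: 8 2,3,4-trimethoxy-4-[(1E)-penta-1,4-dien-1-yl]cyclobut-2-en-1-one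
Product: 11 6-allyl-2,3,4-trimethoxyphenol, via dienylketene 9 (not isolated), via cyclohexadienone tautomer 10 (not isolated)
Conditions: p-xylene, reflux (138 °C)
Reagents that add atoms: none
Why: Moore rearrangement: conrotatory 4π ring opening with the 4-methoxy group rotating outward gives the Z-dienylketene, and 6π electrocyclisation followed by tautomerisation gives the phenol with the free OH next to the allyl group and the former carbinol oxygen para to it; no stereocentre remains.

Step 5
Reactants: 11 6-allyl-2,3,4-trimethoxyphenol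
Product: 12 2-allyl-4,4,5,6-tetramethoxycyclohexa-2,5-dien-1-one (fragment A)
Conditions: PhI(OAc)2 (1.1 equiv), MeOH, 0 °C
Reagents that add atoms: methanol, CO
Why: Oxidative dearomatisation of a para-methoxyphenol: the hypervalent iodine reagent generates a phenoxonium ion that methanol traps at the methoxy-bearing para carbon to give the para-quinone monoketal; no stereocentre is formed.

Step 6
Reactants: 13 resorcinol (benzene-1,3-diol)
Product: 14 1,3-dimethoxybenzene
Conditions: MeI (2.5 equiv), K2CO3, acetone, reflux
Reagents that add atoms: iodomethane, CI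
Why: Williamson ether synthesis (SN2 methylation of both phenoxides); no stereocentre is formed.

Step 7
Reactants: 14 1,3-dimethoxybenzene
Product: 17 2,6-dimethoxyphenol, via aryllithium 15 (not isolated), via arylboronate 16 (not isolated)
Conditions: n-BuLi, THF, 0 °C → rt; B(OMe)3, −78 °C → rt; then AcOH, 30% aq H2O2, 0 °C → rt
Reagents that add atoms: hydrogen peroxide, OO
Why: Directed ortho-metalation between the two methoxy groups, borylation of the aryllithium and oxidative 1,2-migration from boron to oxygen (borylation–oxidation) install the hydroxyl at C2; no stereocentre is formed.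

Step 8
Reactants: 17 2,6-dimethoxyphenol
Product: 18 4-bromo-2,6-dimethoxyphenol
Conditions: N-bromosuccinimide (NBS, 1.0 equiv), CHCl3, −40 °C → rt
Reagents that add atoms: N-bromosuccinimide, O=C1CCC(=O)N1Br
Why: Electrophilic aromatic bromination directed para to the free phenol, the most activated open position; no stereocentre is formed.

Step 9
Reactants: 18 4-bromo-2,6-dimethoxyphenol
Product: 19 5-bromo-1,2,3-trimethoxybenzene
Conditions: MeI, K2CO3, acetone, reflux
Reagents that add atoms: iodomethane, CI
Why: Williamson ether synthesis on the hindered phenoxide; no stereocentre is formed.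

Step 10
Reactants: 19 5-bromo-1,2,3-trimethoxybenzene; 20 (E)-prop-1-en-1-ylboronic acid
Product: 21 1,2,3-trimethoxy-5-[(1E)-prop-1-en-1-yl]benzene (fragment B)
Conditions: Pd(PPh3)4 (3 mol %), K2CO3, 1,4-dioxane/H2O, 90 °C
Reagents that add atoms: none
Why: Suzuki–Miyaura cross-coupling (oxidative addition of zerovalent palladium into the C–Br bond, transmetalation, reductive elimination) proceeds with retention of the alkene geometry of the boronic acid, so only the E-propenylarene forms.

Step 11
Reactants: 12 2-allyl-4,4,5,6-tetramethoxycyclohexa-2,5-dien-1-one; 21 1,2,3-trimethoxy-5-[(1E)-prop-1-en-1-yl]benzene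
Product: 24 rac-(1S,5R,6R,7S)-1-allyl-3,5-dimethoxy-7-methyl-6-(3,4,5-trimethoxyphenyl)bicyclo[3.2.1]oct-2-ene-4,8-dione, via methoxy-oxocarbenium cation 22 (not isolated), via cycloadduct oxocarbenium 23 (not isolated)
Conditions: 2,4,6-trinitrobenzenesulfonic acid (0.2 equiv), MeCN, −35 °C; then H2O, 0 °C
Reagents that add atoms: water, O
Why: Büchi-type cationic [5+2] cycloaddition: acid ionises the ketal to cation 22, the nucleophilic methyl-bearing alkene carbon bonds to the allyl-bearing terminus (future C1), the benzylic cation so formed is captured on the same face by the methoxy-bearing enol-ether carbon (future C5), and hydrolysis of oxocarbenium 23 on quench unveils the C4 carbonyl; the E-alkene geometry becomes the trans C6-aryl/C7-methyl relationship, the compact endo arrangement with the aryl group stacked over the cationic dienone puts aryl endo and methyl exo, and because both faces of the planar cation are equivalent the product is a racemate in which C1, C5, C6 and C7 are fixed relative to one another.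

Step 12
Reactants: 24 rac-(1S,5R,6R,7S)-1-allyl-3,5-dimethoxy-7-methyl-6-(3,4,5-trimethoxyphenyl)bicyclo[3.2.1]oct-2-ene-4,8-dione
Product: 25 rac-(1S,4R,5S,6R,7S)-1-allyl-4-hydroxy-3,5-dimethoxy-7-methyl-6-(3,4,5-trimethoxyphenyl)bicyclo[3.2.1]oct-2-en-8-one
Conditions: NaBH4, CeCl3·7H2O, MeOH, −78 °C
Reagents that add atoms: none
Why: Luche 1,2-reduction: the cerium-activated borohydride reduces the conjugated C4 carbonyl in preference to the C8 ketone buried between two fully substituted bridgeheads, and hydride attacks C4 from the face turned away from the C6–C7 bridge because the other face is covered by the endo aryl group, which places the new hydroxyl on the aryl side and sets C4 as R in the 1S series (the C5 label changes from R to S only through the CIP priorities).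

Step 13
Reactants: 25 rac-(1S,4R,5S,6R,7S)-1-allyl-4-hydroxy-3,5-dimethoxy-7-methyl-6-(3,4,5-trimethoxyphenyl)bicyclo[3.2.1]oct-2-en-8-one
Product: 26 (1S,4R,5S,6R,7S)-1-allyl-3,5-dimethoxy-7-methyl-8-oxo-6-(3,4,5-trimethoxyphenyl)bicyclo[3.2.1]oct-2-en-4-yl (1S,4R)-camphanate (single diastereomer after separation)
Conditions: (1S)-(−)-camphanic chloride, Et3N, 4-(dimethylamino)pyridine (DMAP), CH2Cl2, 0 → 40 °C; then chromatography on SiO2 and crystallisation to separate the two diastereomers
Reagents that add atoms: (1S)-(−)-camphanic chloride, ClC(=O)[C@@]12CC[C@@](C)(C(=O)O1)C2(C)C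
Why: Classical resolution through covalent diastereomers: DMAP-catalysed acylation with an enantiopure acid chloride that has no epimerisable centre turns the two enantiomers into separable diastereomeric esters, the one containing the (1S,4R,5S,6R,7S) alcohol is identified by X-ray crystallography using the known camphanoyl configuration as internal reference, and no stereocentre of the bicycle is touched.

Step 14
Reactants: 26 (1S,4R,5S,6R,7S)-camphanate ester
Product: 27 (1S,4R,5S,6R,7S)-1-allyl-4-hydroxy-3,5-dimethoxy-7-methyl-6-(3,4,5-trimethoxyphenyl)bicyclo[3.2.1]oct-2-en-8-one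
Conditions: K2CO3 (0.3 equiv), MeOH, 0 °C → rt; AcOH quench
Reagents that add atoms: none
Why: Base-catalysed transesterification (methanolysis) of the activated alpha-alkoxy ester by acyl–oxygen cleavage leaves the C4–O bond and thus the C4 configuration untouched, and catalytic base at low temperature is used to keep the beta-hydroxy ketone from retro-aldol opening.

Step 15
Reactants: 27 (1S,4R,5S,6R,7S)-1-allyl-4-hydroxy-3,5-dimethoxy-7-methyl-6-(3,4,5-trimethoxyphenyl)bicyclo[3.2.1]oct-2-en-8-one
Product: 28 (1S,4R,5S,6R,7S)-1-allyl-3,5-dimethoxy-7-methyl-8-oxo-6-(3,4,5-trimethoxyphenyl)bicyclo[3.2.1]oct-2-en-4-yl acetate (CNP0181407.1)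
Conditions: Ac2O, pyridine, 4-(dimethylamino)pyridine (cat.), CH2Cl2, rt
Reagents that add atoms: acetic anhydride, CC(=O)OC(C)=O
Why: DMAP-catalysed O-acylation (esterification) takes place at oxygen with retention at C4 and gives the target.

## Compound list

1 | squaric acid (3,4-dihydroxycyclobut-3-ene-1,2-dione) | OC1=C(O)C(=O)C1=O | starting material
2 | dimethyl squarate (3,4-dimethoxycyclobut-3-ene-1,2-dione) | COC1=C(OC)C(=O)C1=O | intermediate
3 | pent-1-en-4-yne | C=CCC#C | starting material
4 | chlorobis(cyclopentadienyl)[(1E)-penta-1,4-dien-1-yl]zirconium, Cp2Zr(Cl)(alkenyl), formed in situ | C=CC/C=C/[Zr](Cl)(C1C=CC=C1)C1C=CC=C1 | intermediate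
5 | (1E)-1-iodopenta-1,4-diene | C=CC/C=C/I | intermediate
6 | (1E)-penta-1,4-dien-1-yllithium, formed in situ | [Li]/C=C/CC=C | intermediate
7 | lithium 2,3-dimethoxy-4-oxo-1-[(1E)-penta-1,4-dien-1-yl]cyclobut-2-en-1-olate (racemic), formed in situ | [Li]OC1(/C=C/CC=C)C(OC)=C(OC)C1=O | intermediate
8 | 2,3,4-trimethoxy-4-[(1E)-penta-1,4-dien-1-yl]cyclobut-2-en-1-one (racemic) | COC1=C(OC)C(OC)(/C=C/CC=C)C1=O | intermediate
9 | (3Z,5E)-2,3,4-trimethoxynona-1,3,5,8-tetraen-1-one (dienylketene), formed in situ | O=C=C(OC)/C(OC)=C(OC)\C=C\CC=C | intermediate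
10 | 6-allyl-2,3,4-trimethoxycyclohexa-2,4-dien-1-one (racemic), formed in situ | O=C1C(OC)=C(OC)C(OC)=CC1CC=C | intermediate
11 | 6-allyl-2,3,4-trimethoxyphenol | C=CCc1cc(OC)c(OC)c(OC)c1O | intermediate
12 | 2-allyl-4,4,5,6-tetramethoxycyclohexa-2,5-dien-1-one (fragment A) | C=CCC1=CC(OC)(OC)C(OC)=C(OC)C1=O | intermediate
13 | resorcinol (benzene-1,3-diol) | Oc1cccc(O)c1 | starting material
14 | 1,3-dimethoxybenzene | COc1cccc(OC)c1 | intermediate
15 | 2,6-dimethoxyphenyllithium, formed in situ | [Li]c1c(OC)cccc1OC | intermediate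
16 | dimethyl (2,6-dimethoxyphenyl)boronate, formed in situ | COB(OC)c1c(OC)cccc1OC | intermediate
17 | 2,6-dimethoxyphenol | COc1cccc(OC)c1O | intermediate
18 | 4-bromo-2,6-dimethoxyphenol | COc1cc(Br)cc(OC)c1O | intermediate
19 | 5-bromo-1,2,3-trimethoxybenzene | COc1cc(Br)cc(OC)c1OC | intermediate
20 | (E)-prop-1-en-1-ylboronic acid | C/C=C/B(O)O | starting material
21 | 1,2,3-trimethoxy-5-[(1E)-prop-1-en-1-yl]benzene (fragment B) | C/C=C/c1cc(OC)c(OC)c(OC)c1 | intermediate
22 | (5-allyl-2,3-dimethoxy-4-oxocyclohexa-2,5-dien-1-ylidene)(methyl)oxonium, formed in situ | C=CCC1=CC(=[O+]C)C(OC)=C(OC)C1=O | intermediate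
23 | C4 O-methyl oxocarbenium ion of dione 24 (racemate; enantiomer leading to 28 drawn), formed in situ | C=CC[C@]12C=C(OC)C(=[O+]C)[C@](OC)(C1=O)[C@@H](c1cc(OC)c(OC)c(OC)c1)[C@@H]2C | intermediate
24 | rac-(1S,5R,6R,7S)-1-allyl-3,5-dimethoxy-7-methyl-6-(3,4,5-trimethoxyphenyl)bicyclo[3.2.1]oct-2-ene-4,8-dione (enantiomer leading to 28 drawn) | C=CC[C@]12C=C(OC)C(=O)[C@](OC)(C1=O)[C@@H](c1cc(OC)c(OC)c(OC)c1)[C@@H]2C | intermediate
25 | rac-(1S,4R,5S,6R,7S)-1-allyl-4-hydroxy-3,5-dimethoxy-7-methyl-6-(3,4,5-trimethoxyphenyl)bicyclo[3.2.1]oct-2-en-8-one (enantiomer leading to 28 drawn) | C=CC[C@]12C=C(OC)[C@@H](O)[C@](OC)(C1=O)[C@@H](c1cc(OC)c(OC)c(OC)c1)[C@@H]2C | intermediate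
26 | (1S,4R,5S,6R,7S)-1-allyl-3,5-dimethoxy-7-methyl-8-oxo-6-(3,4,5-trimethoxyphenyl)bicyclo[3.2.1]oct-2-en-4-yl (1S,4R)-4,7,7-trimethyl-3-oxo-2-oxabicyclo[2.2.1]heptane-1-carboxylate | C=CC[C@]12C=C(OC)[C@@H](OC(=O)[C@@]34CC[C@@](C)(C(=O)O3)C4(C)C)[C@](OC)(C1=O)[C@@H](c1cc(OC)c(OC)c(OC)c1)[C@@H]2C | intermediate
27 | (1S,4R,5S,6R,7S)-1-allyl-4-hydroxy-3,5-dimethoxy-7-methyl-6-(3,4,5-trimethoxyphenyl)bicyclo[3.2.1]oct-2-en-8-one | C=CC[C@]12C=C(OC)[C@@H](O)[C@](OC)(C1=O)[C@@H](c1cc(OC)c(OC)c(OC)c1)[C@@H]2C | intermediate
28 | (1S,4R,5S,6R,7S)-1-allyl-3,5-dimethoxy-7-methyl-8-oxo-6-(3,4,5-trimethoxyphenyl)bicyclo[3.2.1]oct-2-en-4-yl acetate (CNP0181407.1) | C=CC[C@]12C=C(OC)[C@@H](OC(C)=O)[C@](OC)(C1=O)[C@@H](c1cc(OC)c(OC)c(OC)c1)[C@@H]2C | target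

## Step count and weak points

Total step count: 15.
Longest linear sequence: 10 steps (steps 6–10 and 11–15, from 13 to 28); the branch from 1 or 3 to 28 is 9 steps.

Most likely to fail, first: the alkenyllithium addition of step 3. Dienyllithium 6 carries doubly allylic hydrogens and may isomerise or protonate before it adds to 2. The fallback sets out from 2 and comes back at 11, bringing in the allyl group by a Claisen rearrangement. Vinyllithium (from tetravinylstannane Sn(CH=CH2)4 and MeLi, THF, −78 °C) adds to 2 to give lithium 2,3-dimethoxy-4-oxo-1-vinylcyclobut-2-en-1-olate F1. This is methylated in the same flask with methyl triflate to 2,3,4-trimethoxy-4-vinylcyclobut-2-en-1-one F2. Moore rearrangement in refluxing p-xylene gives 2,3,4-trimethoxyphenol F3. Allyl bromide and K2CO3 in acetone give 1-(allyloxy)-2,3,4-trimethoxybenzene F4. Aromatic Claisen rearrangement in N,N-diethylaniline at 190 °C moves the allyl group to the only free ortho position and gives 11.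

Second: the cationic [5+2] cycloaddition of step 11. The benzylic cation may close on oxygen (hydrobenzofuranone) or the alkene may attack the methoxy-bearing terminus first, and the bicyclic adduct can rearrange under acid. The fallback sets out from 2, 3 and 21 and comes back at 24; it activates a quinone with a Lewis acid instead of ionising a ketal. Compound 3 is deprotonated with n-BuLi (THF, −78 °C) to lithium pent-4-en-1-yn-1-ide F5. This adds to 2 and gives after NH4Cl quench 4-hydroxy-2,3-dimethoxy-4-(pent-4-en-1-yn-1-yl)cyclobut-2-en-1-one F6. Heating in p-xylene (Moore rearrangement of an alkynylcyclobutenone) gives 5-allyl-2,3-dimethoxycyclohexa-2,5-diene-1,4-dione F7. The quinone is complexed with TiCl4/Ti(OiPr)4 in CH2Cl2 at −78 °C and combined with 21 in an Engler-type [5+2] cycloaddition. Aqueous work-up gives rac-(1S,5R,6R,7S)-1-allyl-3-hydroxy-5-methoxy-7-methyl-6-(3,4,5-trimethoxyphenyl)bicyclo[3.2.1]oct-2-ene-4,8-dione F8. O-Methylation of this enolised 1,2-dione with Me2SO4 and K2CO3 in acetone gives 24.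

Third: the camphanate methanolysis of step 14. The free alkoxide of the strained beta-hydroxy ketone can undergo retro-aldol opening or C4 epimerisation, and the hindered ester may need long exposure to base. The fallback sets out from 25 and comes back at 28, replacing the diastereomer resolution (steps 13–15) by an enzymatic kinetic resolution that installs the acetate directly. Racemic 25 is treated with immobilised Candida antarctica lipase B and vinyl acetate in tert-butyl methyl ether at 40 °C. By the Kazlauskas rule (large group the C5 bridgehead side, medium group the C3 enol-ether side) the 4R alcohol is acetylated, giving 28. The unreacted enantiomer of 25 is removed by chromatography. This fallback makes no compound that is not already in the list (entry F0).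

Further compounds
F1 | step 3 | lithium 2,3-dimethoxy-4-oxo-1-vinylcyclobut-2-en-1-olate (racemic) | [Li]OC1(C=C)C(OC)=C(OC)C1=O
F2 | step 3 | 2,3,4-trimethoxy-4-vinylcyclobut-2-en-1-one (racemic) | COC1=C(OC)C(OC)(C=C)C1=O
F3 | step 3 | 2,3,4-trimethoxyphenol | COc1ccc(O)c(OC)c1OC
F4 | step 3 | 1-(allyloxy)-2,3,4-trimethoxybenzene | C=CCOc1ccc(OC)c(OC)c1OC
F5 | step 11 | lithium pent-4-en-1-yn-1-ide | [Li]C#CCC=C
F6 | step 11 | 4-hydroxy-2,3-dimethoxy-4-(pent-4-en-1-yn-1-yl)cyclobut-2-en-1-one (racemic) | C=CCC#CC1(O)C(OC)=C(OC)C1=O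
F7 | step 11 | 5-allyl-2,3-dimethoxycyclohexa-2,5-diene-1,4-dione | C=CCC1=CC(=O)C(OC)=C(OC)C1=O
F8 | step 11 | rac-(1S,5R,6R,7S)-1-allyl-3-hydroxy-5-methoxy-7-methyl-6-(3,4,5-trimethoxyphenyl)bicyclo[3.2.1]oct-2-ene-4,8-dione | C=CC[C@]12C=C(O)C(=O)[C@](OC)(C1=O)[C@@H](c1cc(OC)c(OC)c(OC)c1)[C@@H]2C
F0 | step 14 | none | none
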